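The numbers of this flask come from no measurement; the run is a simulation.

I start from what is left over: each G must take up two E to become D, and any E left over can carry D further.

    D + E → D.E (k1 = 73 /M/s)
    G + E → J + X (k2 = 560 /M/s)
    X + E → J + D (k3 = 120 /M/s)
    D + E → J + L (k4 = 450 /M/s)

| flask | G | E | time |
|---|---|---|---|
| north-west | 5.0 mM | 2.00 mM | 2.5 s |
| north | 5.0 mM | 4.00 mM | 2.5 s |
| south-east | 5.0 mM | 8.00 mM | 2.5 s |
| east | 5.0 mM | 15.0 mM | 2.5 s |
| west | 5.0 mM | 30.0 mM | 2.5 s |

- "hardly changes" means that all values lie within two and a half points (for a concentration: within two and a half percent of the largest)
- run time (north-west): 2.5 s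

- [D] at the end for north-west, north, south-east, east, west, in this order
- how that number moves from the first to the last of them (rises all the way / hardly changes / rises, then falls / falls, then rises / falls all the way)

By hand I compare two amounts. One is the E charged. The other is the E need, the E it takes to bring every G charged as far as D, two per G: 10.0 mM. I call charge over need the cover, and it runs from 0.200 in north-west to 3.00 in west.

At a cover well under one, the charge cannot bring every G to D, so I expect D to stay low. At a cover well over one, E remains beyond the need for step 4, which takes D on to L, so I expect D to fall again.

The side step to D.E does not enter my count. In north-west, with E as charged, the half-life of D by step 4 alone is 0.77 s, shorter than 4.7 s by step 1 alone. So I commit to a row that rises, then falls, with its top near a cover of one. I reckon no row of numbers.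

The forecast gives 0.086 mM, 0.3 mM, 0.65 mM, 0.35 mM and 0.011 mM, so its row rises, then falls. Its ground is this: “Limited E stalls the chain early, while excess E drives D onward”.

The simulation gives 0.0851 mM, 0.307 mM, 0.655 mM, 0.349 mM and 0.0108 mM, so the row rises, then falls, as the forecast said. Read off the row, it turns at a charge of E of 8.6 mM, a cover of 0.860. North-west, at a cover of 0.200, ends with 0.488 % of its E, the limiting reagent, and 62.4 % of its G. With E held at its charge, north-west ends at 0.646 mM of D, not 0.0851 mM: the shrinking supply of E is the largest single effect there. West, at a cover of 3.00, keeps 50.3 % of its E, and its D stands at 0.216 % of the G charged.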